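**Strategy.** Ring carbons are numbered C1 (side chain), C2/C3 (epoxide), C4, C5 and C6 (quaternary). The cyclohexene core is traced back to a prochiral cyclobutanol. Its four ring carbons are C6 (methyl, pyranone), the flanking C1 and C5, and the carbinol carbon that becomes C2; an allenyl group on that carbinol supplies C3, C4 and the C4 methyl. A rhodium-catalysed, ligand-controlled C–C cleavage and ring expansion converts this cyclobutanol into a cyclohexenone, sets C6 as one enantiomer and leaves a C2 ketone through which the C1 side chain, the C2 methyl and the ring diene are installed. Face-selective diene epoxidation and a reagent-controlled syn-aldol reaction with pentan-3-one complete the target.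

Key step: step 7

Remark: Pyr stands for the 6-methoxy-3,5-dimethyl-4-oxo-4H-pyran-2-yl group; its carbonyl, flanked by two methyls, is assumed inert to the organometallic reagents used at low temperature.

Assumption: the antipode of the Ipc reagent in step 13 is the one that gives the drawn configuration (attack on the re face of the aldehyde); otherwise the mirror-image reagent is used with no other change. The bisphosphine in step 7 is used as the enantiomer that delivers the drawn configuration.

Step 1
Reactants: 1 methyl 3,3-dimethoxycyclobutane-1-carboxylate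
Product: 3 methyl 3,3-dimethoxy-1-methylcyclobutane-1-carboxylate, via lithium enolate 2 (not isolated)
Conditions: LDA, THF, −78 °C; MeI, −78 to 0 °C
Reagents that add atoms: iodomethane, CI
Why: Ester enolate alkylation (SN2 on iodomethane) installs the methyl of the future quaternary C6; no stereocentre is formed.

Step 2
Reactants: 3 methyl 3,3-dimethoxy-1-methylcyclobutane-1-carboxylate; 4 methyl 2-methyl-3-oxopentanoate
Product: 6 methyl 5-(3,3-dimethoxy-1-methylcyclobutyl)-2,4-dimethyl-3,5-dioxopentanoate, via dianion 5 (not isolated)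
Conditions: 4 (2.2 equiv), NaH, THF, 0 °C; n-BuLi, 0 °C; then 3, 0 °C to rt; aq. HCl work-up
Reagents that add atoms: none
Why: Claisen-type γ-acylation of the β-keto ester dianion by the methyl ester (excess dianion covers the acidic product) should give the 3,5-diketo ester as tautomers and epimers that converge in step 3.

Step 3
Reactants: 6 methyl 5-(3,3-dimethoxy-1-methylcyclobutyl)-2,4-dimethyl-3,5-dioxopentanoate
Product: 7 6-(3,3-dimethoxy-1-methylcyclobutyl)-4-hydroxy-3,5-dimethyl-2H-pyran-2-one
Conditions: DBU, toluene, 80 °C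
Reagents that add atoms: none
Why: Base-mediated enol lactonisation (cyclocondensation with loss of methanol) gives the aromatic 4-hydroxy-2-pyranone and erases the two labile stereocentres.

Step 4
Reactants: 7 6-(3,3-dimethoxy-1-methylcyclobutyl)-4-hydroxy-3,5-dimethyl-2H-pyran-2-one
Product: 9 2-methoxy-3,5-dimethyl-6-(1-methyl-3-oxocyclobutyl)-4H-pyran-4-one, via ketal pyranone 8 (not isolated)
Conditions: MeOTf, CH2Cl2, rt; then 1 M aq. HCl, THF, rt; NaHCO3 work-up
Reagents that add atoms: methyl trifluoromethanesulfonate, COS(=O)(=O)C(F)(F)F; water, O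
Why: O-Methylation at the lactone carbonyl oxygen by the hard alkylating agent should give the 2-methoxy-4-pyranone tautomer (as with methyl fluorosulfonate), and dilute acid then hydrolyses the dimethyl ketal to the cyclobutanone; no stereocentre is formed.

Step 5
Reactants: 9 2-methoxy-3,5-dimethyl-6-(1-methyl-3-oxocyclobutyl)-4H-pyran-4-one
Product: 10 2-(cis-3-ethynyl-3-hydroxy-1-methylcyclobutyl)-6-methoxy-3,5-dimethyl-4H-pyran-4-one (hydroxyl cis to Pyr)
Conditions: HC≡CMgBr, THF, −78 to −40 °C; aq. NH4Cl
Reagents that add atoms: ethynylmagnesium bromide, C#C[Mg]Br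
Why: Grignard 1,2-addition to the strained ketone occurs on the face of the puckered ring anti to the bulkier pyranone, giving the carbinol with hydroxyl cis to Pyr; the minor epimer is removed by chromatography so that step 7 starts from one achiral isomer.

Step 6
Reactants: 10 2-(cis-3-ethynyl-3-hydroxy-1-methylcyclobutyl)-6-methoxy-3,5-dimethyl-4H-pyran-4-one
Product: 11 2-[cis-3-hydroxy-1-methyl-3-(propa-1,2-dien-1-yl)cyclobutyl]-6-methoxy-3,5-dimethyl-4H-pyran-4-one
Conditions: (CH2O)n, CuI (0.5 equiv), Cy2NH, dioxane, 100 °C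
Reagents that add atoms: formaldehyde (from paraformaldehyde), C=O
Why: Crabbé homologation (copper-mediated Mannich reaction, then 1,5-hydride transfer with loss of imine) converts the terminal alkyne into the terminal allene without changing the cis relationship on the ring.

Step 7
Reactants: 11 2-[cis-3-hydroxy-1-methyl-3-(propa-1,2-dien-1-yl)cyclobutyl]-6-methoxy-3,5-dimethyl-4H-pyran-4-one
Product: 12 (R)-3,5-dimethyl-5-(6-methoxy-3,5-dimethyl-4-oxo-4H-pyran-2-yl)cyclohex-2-en-1-one
Conditions: [Rh(OH)(cod)]2 (2.5 mol%), DTBM-SEGPHOS (6 mol%, the antipode that furnishes (R)-12), toluene, 80 °C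
Reagents that add atoms: none
Why: The monovalent rhodium alkoxide of 11 undergoes strain-releasing β-carbon elimination of one of the two enantiotopic ring C–C bonds, giving an allenyl ketone tethered to a primary alkyl–rhodium; this adds in a 1,4-sense to the central allene carbon, and protonation and tautomerisation of the rhodium dienolate give the conjugated enone and return the catalyst. The closest known reaction type is the enantioselective rhodium-catalysed C–C activation and ring expansion of allenyl tert-cyclobutanols to 3-methyl-5,5-disubstituted cyclohex-2-enones. The only ring closed is the six-membered carbocycle, by 6-endo carbometalation onto the allenyl ketone: the cyclobutane carbons become C2, C1, C6 and C5, the two inserted allene carbons become C3 and C4, and the allene terminus becomes the C4 methyl. The one new stereocentre, C6, is set by the chiral bisphosphine on rhodium in the bond-selecting β-carbon elimination (catalyst control). The step needs clean discrimination of the enantiotopic bonds, which requires the single cis isomer 11 from step 5, and ring closure faster than protodemetalation; β-hydride elimination cannot compete because the carbon β to rhodium is the quaternary C6.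

Step 8
Reactants: 12 (R)-3,5-dimethyl-5-Pyr-cyclohex-2-en-1-one; 13 2-bromo-3,3-diethoxyprop-1-ene
Product: 16 (5R,6S)-6-(3,3-diethoxyprop-1-en-2-yl)-3,5-dimethyl-5-Pyr-cyclohex-2-en-1-one (side chain cis to Pyr), via lithium enolate 14 (not isolated), via lithium dienolate 15 (not isolated)
Conditions: LiHMDS (2.2 equiv), THF, −78 °C; Pd2(dba)3 (2.5 mol%), P(t-Bu)3 (10 mol%), 13, −78 °C to rt; AcOH, −78 °C
Reagents that add atoms: none
Why: Palladium-catalysed α-alkenylation of the kinetic α′-enolate (zerovalent palladium inserts into the C–Br bond of 13, then C–C reductive elimination) gives a ketone that is deprotonated again to the dienolate, and kinetic C-protonation of this at C1 on the face anti to the pseudo-axial pyranone (allylic strain holds the C6 methyl in the enolate plane) should place the side chain cis to Pyr.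

Step 9
Reactants: 16 (5R,6S)-6-(3,3-diethoxyprop-1-en-2-yl)-3,5-dimethyl-5-Pyr-cyclohex-2-en-1-one
Product: 17 (5R,6S)-6-(3,3-diethoxyprop-1-en-2-yl)-1,3,5-trimethyl-5-Pyr-cyclohex-2-en-1-ol (new methyl trans, hydroxyl cis to the C1 side chain)
Conditions: MeLi, CeCl3, THF, −78 °C
Reagents that add atoms: methyllithium, [Li]C
Why: Organocerium 1,2-addition, weakly basic so that the doubly activated C1–H is not removed, delivers the C2 methyl anti to the C1 substituent; the configuration of this carbinol is irrelevant because C2 becomes sp2 in step 10.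

Step 10
Reactants: 17 (5R,6S)-6-(3,3-diethoxyprop-1-en-2-yl)-1,3,5-trimethyl-5-Pyr-cyclohex-2-en-1-ol
Product: 20 2-[(1R,6S)-6-(3,3-diethoxyprop-1-en-2-yl)-1,3,5-trimethylcyclohexa-2,4-dien-1-yl]-6-methoxy-3,5-dimethyl-4H-pyran-4-one, via sulfenate 18 (not isolated), via allylic sulfoxide 19 (not isolated)
Conditions: 2,4-(O2N)2C6H3SCl, Et3N, ClCH2CH2Cl, 0 °C then 60 °C
Reagents that add atoms: none
Why: Sulfenylation of the tertiary allylic alcohol, suprafacial [2,3]-sigmatropic sulfenate-to-sulfoxide rearrangement to C4 and thermal syn-elimination towards C5–H amount to a 1,4-dehydration that can only use hydrogens β to C4, so C1–H and its stereocentre are untouched and the C2=C3/C4=C5 diene should result (loss of a C4-methyl hydrogen is the competing path).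

Step 11
Reactants: 20 diene acetal (as above)
Product: 21 2-[(1S,6R)-2,4,6-trimethyl-6-Pyr-cyclohexa-2,4-dien-1-yl]prop-2-enal
Conditions: PPTS, acetone/H2O, rt
Reagents that add atoms: water, O
Why: Mild acid hydrolysis of the labile allylic acetal releases the 2-substituted acrolein without epimerising C1 or isomerising the diene.

Step 12
Reactants: 21 2-[(1S,6R)-2,4,6-trimethyl-6-Pyr-cyclohexa-2,4-dien-1-yl]prop-2-enal
Product: 22 2-[(1R,4R,5S,6S)-2,4,6-trimethyl-4-Pyr-7-oxabicyclo[4.1.0]hept-2-en-5-yl]prop-2-enal (epoxide oxygen anti to Pyr and to the side chain)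
Conditions: DMDO, acetone, −40 to −20 °C
Reagents that add atoms: dimethyldioxirane, CC1(C)OO1
Why: Electrophilic epoxidation with the neutral dioxirane ignores the electron-poor enal and should attack the diene at C2=C3 on the face anti to the pyranone and the C1 side chain (C1 carries only hydrogen on that face, whereas C4=C5 is shielded there by the C6 methyl), setting C2 and C3.

Step 13
Reactants: 22 epoxy enal (as above); 23 pentan-3-one
Product: 25 (4R,5R)-5-hydroxy-4-methyl-6-[(1R,4R,5R,6S)-2,4,6-trimethyl-4-Pyr-7-oxabicyclo[4.1.0]hept-2-en-5-yl]hept-6-en-3-one (target CNP0233636.2), via enol borinate 24 (not isolated)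
Conditions: 23, (+)-Ipc2BOTf, i-Pr2NEt, CH2Cl2, −78 °C; then 22, −78 to −20 °C; H2O2, MeOH, pH 7 buffer, 0 °C
Reagents that add atoms: none
Why: Boron aldol reaction through a chair Zimmerman–Traxler transition state, in which the (Z)-enol diisopinocampheylborinate gives the syn aldol and the isopinocampheyl ligands direct attack to the re face of the aldehyde (reagent control), sets the carbinol and the methyl-bearing stereocentres.

**Compound list**

1 | methyl 3,3-dimethoxycyclobutane-1-carboxylate | COC(=O)C1CC(OC)(OC)C1 | starting material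
2 | lithium enolate of 1 | [Li+].COC([O-])=C1CC(OC)(OC)C1 | intermediate
3 | methyl 3,3-dimethoxy-1-methylcyclobutane-1-carboxylate | COC(=O)C1(C)CC(OC)(OC)C1 | intermediate
4 | methyl 2-methyl-3-oxopentanoate | CCC(=O)C(C)C(=O)OC | starting material
5 | sodium lithium dianion (bis-enolate) of 4 | [Na+].[Li+].CC=C([O-])C(C)=C([O-])OC | intermediate
6 | methyl 5-(3,3-dimethoxy-1-methylcyclobutyl)-2,4-dimethyl-3,5-dioxopentanoate | COC(=O)C(C)C(=O)C(C)C(=O)C1(C)CC(OC)(OC)C1 | intermediate
7 | 6-(3,3-dimethoxy-1-methylcyclobutyl)-4-hydroxy-3,5-dimethyl-2H-pyran-2-one | COC1(OC)CC(C)(C1)c1oc(=O)c(C)c(O)c1C | intermediate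
8 | 2-(3,3-dimethoxy-1-methylcyclobutyl)-6-methoxy-3,5-dimethyl-4H-pyran-4-one | COC1(OC)CC(C)(C1)c1oc(OC)c(C)c(=O)c1C | intermediate
9 | 2-methoxy-3,5-dimethyl-6-(1-methyl-3-oxocyclobutyl)-4H-pyran-4-one | O=C1CC(C)(C1)c1oc(OC)c(C)c(=O)c1C | intermediate
10 | 2-(cis-3-ethynyl-3-hydroxy-1-methylcyclobutyl)-6-methoxy-3,5-dimethyl-4H-pyran-4-one (hydroxyl cis to Pyr) | C#C[C@@]1(O)C[C@](C)(c2oc(OC)c(C)c(=O)c2C)C1 | intermediate
11 | 2-[cis-3-hydroxy-1-methyl-3-(propa-1,2-dien-1-yl)cyclobutyl]-6-methoxy-3,5-dimethyl-4H-pyran-4-one | C=C=C[C@@]1(O)C[C@](C)(c2oc(OC)c(C)c(=O)c2C)C1 | intermediate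
12 | (R)-3,5-dimethyl-5-(6-methoxy-3,5-dimethyl-4-oxo-4H-pyran-2-yl)cyclohex-2-en-1-one | C1C(=O)C=C(C)C[C@@]1(C)c1oc(OC)c(C)c(=O)c1C | intermediate
13 | 2-bromo-3,3-diethoxyprop-1-ene | C=C(Br)C(OCC)OCC | starting material
14 | lithium α′-enolate of 12 | [Li+].C1=C([O-])C=C(C)C[C@@]1(C)c1oc(OC)c(C)c(=O)c1C | intermediate
15 | lithium dienolate of 16 | [Li+].C=C(C(OCC)OCC)C1=C([O-])C=C(C)C[C@@]1(C)c1oc(OC)c(C)c(=O)c1C | intermediate
16 | (5R,6S)-6-(3,3-diethoxyprop-1-en-2-yl)-3,5-dimethyl-5-Pyr-cyclohex-2-en-1-one | C=C(C(OCC)OCC)[C@H]1C(=O)C=C(C)C[C@@]1(C)c1oc(OC)c(C)c(=O)c1C | intermediate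
17 | (5R,6S)-6-(3,3-diethoxyprop-1-en-2-yl)-1,3,5-trimethyl-5-Pyr-cyclohex-2-en-1-ol (hydroxyl cis to the side chain) | C=C(C(OCC)OCC)[C@H]1[C@@](C)(O)C=C(C)C[C@@]1(C)c1oc(OC)c(C)c(=O)c1C | intermediate
18 | 2,4-dinitrobenzenesulfenate ester of 17 | C=C(C(OCC)OCC)[C@H]1[C@@](C)(OSc2ccc(cc2[N+](=O)[O-])[N+](=O)[O-])C=C(C)C[C@@]1(C)c1oc(OC)c(C)c(=O)c1C | intermediate
19 | rearranged allylic 2,4-dinitrophenyl sulfoxide (sulfur on C4, cis to the side chain) | C=C(C(OCC)OCC)[C@H]1C(C)=C[C@@](C)(S(=O)c2ccc(cc2[N+](=O)[O-])[N+](=O)[O-])C[C@@]1(C)c1oc(OC)c(C)c(=O)c1C | intermediate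
20 | 2-[(1R,6S)-6-(3,3-diethoxyprop-1-en-2-yl)-1,3,5-trimethylcyclohexa-2,4-dien-1-yl]-6-methoxy-3,5-dimethyl-4H-pyran-4-one | C=C(C(OCC)OCC)[C@H]1C(C)=CC(C)=C[C@@]1(C)c1oc(OC)c(C)c(=O)c1C | intermediate
21 | 2-[(1S,6R)-2,4,6-trimethyl-6-Pyr-cyclohexa-2,4-dien-1-yl]prop-2-enal | C=C(C=O)[C@H]1C(C)=CC(C)=C[C@@]1(C)c1oc(OC)c(C)c(=O)c1C | intermediate
22 | 2-[(1R,4R,5S,6S)-2,4,6-trimethyl-4-Pyr-7-oxabicyclo[4.1.0]hept-2-en-5-yl]prop-2-enal | C=C(C=O)[C@H]1[C@]2(C)O[C@@H]2C(C)=C[C@@]1(C)c1oc(OC)c(C)c(=O)c1C | intermediate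
23 | pentan-3-one | CCC(=O)CC | starting material
24 | (Z)-pent-2-en-3-yl di[(+)-isopinocampheyl]borinate | C/C=C(\OB([C@H]1C[C@H]2C[C@@H]([C@@H]1C)C2(C)C)[C@H]1C[C@H]2C[C@@H]([C@@H]1C)C2(C)C)CC | intermediate
25 | (4R,5R)-5-hydroxy-4-methyl-6-[(1R,4R,5R,6S)-2,4,6-trimethyl-4-Pyr-7-oxabicyclo[4.1.0]hept-2-en-5-yl]hept-6-en-3-one (CNP0233636.2) | C=C([C@H](O)[C@@H](C)C(=O)CC)[C@H]1[C@]2(C)O[C@@H]2C(C)=C[C@@]1(C)c1oc(OC)c(C)c(=O)c1C | target

**Step count and risks**

Total step count: 13. Longest linear sequence: 13 steps (1 to 25); 4, 13 and 23 are commercial partners.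

Step 8 is the most likely to fail. Coupling at the α′-carbon next to the quaternary C6 may be slow, the enolate may equilibrate to the extended dienolate and couple at the γ-position, and the quench may give the conjugated alkylidene isomer or the wrong C1 epimer. The fallback replaces the cross-coupling by aldol chemistry and sets out from 12. Enolate 14 (LDA, THF, −78 °C) adds to 1,1-diethoxypropan-2-one to give the tertiary aldol F1. Dehydration (MsCl, Et3N, DMAP, then DBU) gives the conjugated alkylidene ketone F2. γ-Deprotonation at its allylic methyl (LDA, THF/HMPA, −78 °C) followed by kinetic α-protonation with AcOH deconjugates the alkene and sets C1 as in the main route, so the sequence comes back at 16.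

Step 10 is the second risk. The sulfoxide may eliminate towards a hydrogen of the C4 methyl instead of C5–H, giving an exocyclic methylene isomer that cannot be corrected without endangering C1, and sulfenylation of the hindered tertiary alcohol may be incomplete. The fallback fixes the diene position by cross-coupling instead of elimination; it sets out from 12 and bypasses 13 to 20.
- Aldol addition of 14 to 2,2-diethoxyacetaldehyde gives the aldol F3, and dehydration (MsCl, Et3N, then DBU) gives the alkylidene enone F4, in which C1 carries no hydrogen.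
- KHMDS can then form only the extended enolate by removing C5–H, and PhNTf2 traps it as the trienyl triflate F5.
- Pd(PPh3)4-catalysed coupling with trimethylboroxine (K2CO3, dioxane) installs the C2 methyl and gives the tetraene acetal F6.
- PPTS in aqueous acetone gives the conjugated trienal F7.
- 1,4-Reduction with [(Ph3P)CuH]6 delivers hydride to C1 anti to the pyranone and gives the saturated aldehyde F8.
- α-Methylenation with Eschenmoser's salt and Et3N comes back to the route at 21.

Step 12 is the third risk. The dioxirane may not distinguish the two trisubstituted ring alkenes well enough, may attack the hindered face, or the vinyl epoxide may open under traces of acid. The fallback sets out from 21 and replaces substrate control by catalyst control: a Shi epoxidation (fructose-derived chiral ketone or its antipode, Oxone, K2CO3 buffer, MeCN/dimethoxymethane/water, 0 °C), using the ketone antipode whose spiro transition state matches the required face of C2=C3. It comes back at 22 and makes no new compound.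

Further compounds
F1 | step 8 | 6-(1,1-diethoxy-2-hydroxypropan-2-yl)-3,5-dimethyl-5-Pyr-cyclohex-2-en-1-one (tertiary aldol, 5R) | CC(O)(C(OCC)OCC)C1C(=O)C=C(C)C[C@@]1(C)c1oc(OC)c(C)c(=O)c1C
F2 | step 8 | 6-(1,1-diethoxypropan-2-ylidene)-3,5-dimethyl-5-Pyr-cyclohex-2-en-1-one (alkylidene ketone, 5R) | CC(C(OCC)OCC)=C1C(=O)C=C(C)C[C@@]1(C)c1oc(OC)c(C)c(=O)c1C
F3 | step 10 | 6-(2,2-diethoxy-1-hydroxyethyl)-3,5-dimethyl-5-Pyr-cyclohex-2-en-1-one (aldol, 5R) | CCOC(OCC)C(O)C1C(=O)C=C(C)C[C@@]1(C)c1oc(OC)c(C)c(=O)c1C
F4 | step 10 | 6-(2,2-diethoxyethylidene)-3,5-dimethyl-5-Pyr-cyclohex-2-en-1-one (alkylidene enone, 5R) | CCOC(OCC)C=C1C(=O)C=C(C)C[C@@]1(C)c1oc(OC)c(C)c(=O)c1C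
F5 | step 10 | 6-(2,2-diethoxyethylidene)-3,5-dimethyl-5-Pyr-cyclohexa-1,3-dien-1-yl trifluoromethanesulfonate (trienyl triflate) | CCOC(OCC)C=C1C(OS(=O)(=O)C(F)(F)F)=CC(C)=C[C@@]1(C)c1oc(OC)c(C)c(=O)c1C
F6 | step 10 | 2-[6-(2,2-diethoxyethylidene)-1,3,5-trimethylcyclohexa-2,4-dien-1-yl]-6-methoxy-3,5-dimethyl-4H-pyran-4-one (tetraene acetal) | CCOC(OCC)C=C1C(C)=CC(C)=C[C@@]1(C)c1oc(OC)c(C)c(=O)c1C
F7 | step 10 | 2-(2,4,6-trimethyl-6-Pyr-cyclohexa-2,4-dien-1-ylidene)acetaldehyde (trienal) | O=CC=C1C(C)=CC(C)=C[C@@]1(C)c1oc(OC)c(C)c(=O)c1C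
F8 | step 10 | 2-[(1S,6R)-2,4,6-trimethyl-6-Pyr-cyclohexa-2,4-dien-1-yl]acetaldehyde (side chain cis to Pyr) | O=CC[C@H]1C(C)=CC(C)=C[C@@]1(C)c1oc(OC)c(C)c(=O)c1C
F0 | step 12 | none | none
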